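**Retrosynthetic overview**
- Target ⇐ PGA1 by acetylation of the 15-hydroxyl ⇐ PGA1 methyl ester by enzymatic ester cleavage.
- Cyclopentenone (C9 ketone, C10=C11) ⇐ 9-nitrocyclopent-9-ene by a vinylogous oxidative Nef reaction; no 11-oxygenated (PGE-type) intermediate is used.
- 15S carbinol ⇐ C15 enone by reagent-controlled reduction; C13=C14 ⇐ Horner–Wadsworth–Emmons olefination of a C13 aldehyde.
- Key step and only ring formation: organocatalytic formal [3+2] of succinaldehyde with a nitroalkene. The enamine Michael addition makes C8–C12 and sets C8; the intramolecular Henry reaction makes C9–C10 and closes the cyclopentane.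
- Nitroalkene ⇐ methyl 8-oxooctanoate + nitromethane; succinaldehyde ⇐ 2,5-dimethoxytetrahydrofuran.

Assumption: the target is 15-O-acetyl-PGA1 (8R,12S,15S; atom locants in the Why lines follow prostane numbering), and compounds 1, 2, 6, 8 and the prolinol silyl ether catalyst are bought.

**Step 1**
Reactants: 1 methyl 8-oxooctanoate; 2 nitromethane
Product: 3 methyl 8-hydroxy-9-nitrononanoate
Conditions: MeNO2 (5 equiv), Et3N (0.3 equiv), THF, 0 °C to rt
Reagents that add atoms: none
Why: Base-catalysed Henry (nitroaldol) addition to an unhindered aliphatic aldehyde; the new carbinol centre is racemic and is removed in step 2.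

**Step 2**
Reactants: 3 methyl 8-hydroxy-9-nitrononanoate
Product: 5 methyl (E)-9-nitronon-8-enoate, via nitro mesylate 4 (not isolated)
Conditions: MsCl (1.2 equiv), Et3N (2.5 equiv), CH2Cl2, −20 to 0 °C
Reagents that add atoms: none
Why: O-mesylation followed by E1cB elimination of the β-nitro mesylate gives the thermodynamically favoured (E)-nitroalkene.

**Step 3**
Reactants: 6 2,5-dimethoxytetrahydrofuran
Product: 7 succinaldehyde
Conditions: H2O, 90 °C, 2 h; then distil, use at once
Reagents that add atoms: water, O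
Why: Thermal acetal hydrolysis of the cyclic bis-acetal releases the dialdehyde, which is used fresh because it oligomerises on standing.

**Step 4**
Reactants: 5 methyl (E)-9-nitronon-8-enoate; 7 succinaldehyde; 8 dimethyl (2-oxoheptyl)phosphonate
Product: 11 methyl 7-[(1R,5R)-3-hydroxy-2-nitro-5-[(1E)-3-oxooct-1-en-1-yl]cyclopentyl]heptanoate, via syn Michael adduct 9 (not isolated), via formyl nitrocyclopentanol 10 (not isolated)
Conditions: 7 (1.5 equiv), (S)-2-[diphenyl(trimethylsilyloxy)methyl]pyrrolidine (10 mol %), 4-nitrophenol (10 mol %), MeCN, rt; then iPr2NEt, 0 °C; then 8 (2.5 equiv), LiCl, iPr2NEt, 0 °C to rt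
Reagents that add atoms: none
Why: Hayashi–Jørgensen enamine catalysis: the enamine of 7 adds to the nitroalkene through the acyclic synclinal transition state, giving the syn adduct and fixing C8 as R; iPr2NEt then closes the ring by a 5-exo intramolecular Henry reaction and equilibrates the enolisable formyl-bearing C12 to the more stable trans relationship with the C8 chain, and a Masamune–Roush Horner–Wadsworth–Emmons olefination of the remaining aldehyde gives the (E)-enone.

**Step 5**
Reactants: 11 methyl 7-[(1R,5R)-3-hydroxy-2-nitro-5-[(1E)-3-oxooct-1-en-1-yl]cyclopentyl]heptanoate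
Product: 12 methyl 7-[(1R,5R)-2-nitro-5-[(1E)-3-oxooct-1-en-1-yl]cyclopent-2-en-1-yl]heptanoate
Conditions: Al2O3 (acidic), ClCH2CH2Cl, 60 °C
Reagents that add atoms: none
Why: Alumina-promoted dehydration of the β-nitro alcohol gives the conjugated 1-nitrocyclopentene and erases the two undefined centres at C9 and C10, leaving C8 and C12 untouched.

**Step 6**
Reactants: 12 methyl 7-[(1R,5R)-2-nitro-5-[(1E)-3-oxooct-1-en-1-yl]cyclopent-2-en-1-yl]heptanoate
Product: 14 methyl 7-[(1R,5R)-5-[(1E,3S)-3-hydroxyoct-1-en-1-yl]-2-nitrocyclopent-2-en-1-yl]heptanoate, via chloroborinate ester 13 (not isolated)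
Conditions: (−)-Ipc2BCl (from (+)-α-pinene, 2.5 equiv), THF, −40 to −20 °C; then H2O
Reagents that add atoms: none
Why: Brown asymmetric reduction with B-chlorodiisopinocampheylborane: hydride is delivered through a six-membered boat transition state with the alkenyl group as the large substituent, giving the 15S alcohol under reagent control while the ester and nitroalkene are not reduced.

**Step 7**
Reactants: 14 methyl 7-[(1R,5R)-5-[(1E,3S)-3-hydroxyoct-1-en-1-yl]-2-nitrocyclopent-2-en-1-yl]heptanoate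
Product: 15 methyl 7-[(1R,2S)-2-[(1E,3S)-3-hydroxyoct-1-en-1-yl]-5-oxocyclopent-3-en-1-yl]heptanoate
Conditions: DABCO (2 equiv), O2 (1 atm), MeCN, 0 °C to rt
Reagents that add atoms: dioxygen, O=O
Why: Vinylogous base-mediated aerobic (oxidative) Nef reaction: DABCO removes the γ-proton at C11 to give the dienyl nitronate, which is oxygenated at the nitro-bearing C9 and loses nitrite, so the C9 ketone appears with C10=C11 already in place; C12 is untouched and the trans arrangement is the thermodynamic one at the now enolisable C8.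

**Step 8**
Reactants: 15 methyl 7-[(1R,2S)-2-[(1E,3S)-3-hydroxyoct-1-en-1-yl]-5-oxocyclopent-3-en-1-yl]heptanoate
Product: 16 7-[(1R,2S)-2-[(1E,3S)-3-hydroxyoct-1-en-1-yl]-5-oxocyclopent-3-en-1-yl]heptanoic acid
Conditions: porcine liver esterase (EC 3.1.1.1), NaH2PO4/Na2HPO4 buffer pH 7.4–acetone (9:1), 30 °C
Reagents that add atoms: water, O
Why: Enzymatic hydrolysis of the unhindered primary methyl ester at neutral pH avoids the base-induced double-bond migration of the 4,5-disubstituted cyclopentenone; no stereocentre is touched.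

**Step 9**
Reactants: 16 7-[(1R,2S)-2-[(1E,3S)-3-hydroxyoct-1-en-1-yl]-5-oxocyclopent-3-en-1-yl]heptanoic acid
Product: 18 7-[(1R,2S)-2-[(1E,3S)-3-acetoxyoct-1-en-1-yl]-5-oxocyclopent-3-en-1-yl]heptanoic acid, via mixed acetic anhydride 17 (not isolated)
Conditions: Ac2O (3 equiv), pyridine, CH2Cl2, 0 °C to rt; then H2O–THF, rt
Reagents that add atoms: acetic anhydride, CC(=O)OC(C)=O
Why: Pyridine-mediated O-acylation of the secondary allylic alcohol with retention at C15 (the C–O bond is not broken); the carboxyl group is transiently acetylated to the mixed anhydride, which water cleaves at the acetyl carbonyl during work-up.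

**Compound list**
1 | methyl 8-oxooctanoate | COC(=O)CCCCCCC=O | starting material
2 | nitromethane | C[N+](=O)[O-] | starting material
3 | methyl 8-hydroxy-9-nitrononanoate (racemic) | COC(=O)CCCCCCC(O)C[N+](=O)[O-] | intermediate
4 | methyl 8-(methanesulfonyloxy)-9-nitrononanoate (racemic nitro mesylate) | COC(=O)CCCCCCC(OS(C)(=O)=O)C[N+](=O)[O-] | intermediate
5 | methyl (E)-9-nitronon-8-enoate | COC(=O)CCCCCC/C=C/[N+](=O)[O-] | intermediate
6 | 2,5-dimethoxytetrahydrofuran (cis/trans mixture) | COC1CCC(OC)O1 | starting material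
7 | succinaldehyde (butanedial) | O=CCCC=O | intermediate
8 | dimethyl (2-oxoheptyl)phosphonate | CCCCCC(=O)CP(=O)(OC)OC | starting material
9 | methyl (8R,9R)-9-formyl-8-(nitromethyl)-11-oxoundecanoate (syn Michael adduct) | O=C[C@H](CC=O)[C@@H](CCCCCCC(=O)OC)C[N+](=O)[O-] | intermediate
10 | methyl 7-[(1R,5S)-5-formyl-3-hydroxy-2-nitrocyclopentyl]heptanoate (side chains trans; epimer mixture at the nitro and hydroxy carbons) | O=C[C@H]1CC(O)C([N+](=O)[O-])[C@@H]1CCCCCCC(=O)OC | intermediate
11 | methyl 7-[(1R,5R)-3-hydroxy-2-nitro-5-[(1E)-3-oxooct-1-en-1-yl]cyclopentyl]heptanoate (epimer mixture at the nitro and hydroxy carbons) | CCCCCC(=O)/C=C/[C@H]1CC(O)C([N+](=O)[O-])[C@@H]1CCCCCCC(=O)OC | intermediate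
12 | methyl 7-[(1R,5R)-2-nitro-5-[(1E)-3-oxooct-1-en-1-yl]cyclopent-2-en-1-yl]heptanoate | CCCCCC(=O)/C=C/[C@H]1CC=C([N+](=O)[O-])[C@@H]1CCCCCCC(=O)OC | intermediate
13 | methyl 7-[(1R,5R)-5-[(1E,3S)-3-[chloro(isopinocampheyl)boranyloxy]oct-1-en-1-yl]-2-nitrocyclopent-2-en-1-yl]heptanoate (chloroborinate ester) | C[C@H]1[C@H](B(Cl)O[C@@H](CCCCC)/C=C/[C@H]2CC=C([N+](=O)[O-])[C@@H]2CCCCCCC(=O)OC)C[C@@H]3C[C@H]1C3(C)C | intermediate
14 | methyl 7-[(1R,5R)-5-[(1E,3S)-3-hydroxyoct-1-en-1-yl]-2-nitrocyclopent-2-en-1-yl]heptanoate | CCCCC[C@H](O)/C=C/[C@H]1CC=C([N+](=O)[O-])[C@@H]1CCCCCCC(=O)OC | intermediate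
15 | methyl 7-[(1R,2S)-2-[(1E,3S)-3-hydroxyoct-1-en-1-yl]-5-oxocyclopent-3-en-1-yl]heptanoate (PGA1 methyl ester) | CCCCC[C@H](O)/C=C/[C@H]1C=CC(=O)[C@@H]1CCCCCCC(=O)OC | intermediate
16 | 7-[(1R,2S)-2-[(1E,3S)-3-hydroxyoct-1-en-1-yl]-5-oxocyclopent-3-en-1-yl]heptanoic acid (PGA1) | CCCCC[C@H](O)/C=C/[C@H]1C=CC(=O)[C@@H]1CCCCCCC(=O)O | intermediate
17 | acetic 7-[(1R,2S)-2-[(1E,3S)-3-acetoxyoct-1-en-1-yl]-5-oxocyclopent-3-en-1-yl]heptanoic anhydride | CCCCC[C@@H](/C=C/[C@H]1C=CC(=O)[C@@H]1CCCCCCC(=O)OC(C)=O)OC(C)=O | intermediate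
18 | 7-[(1R,2S)-2-[(1E,3S)-3-acetoxyoct-1-en-1-yl]-5-oxocyclopent-3-en-1-yl]heptanoic acid (15-O-acetyl-PGA1, CNP0281518.1) | CCCCC[C@@H](/C=C/[C@H]1C=CC(=O)[C@@H]1CCCCCCC(=O)O)OC(C)=O | target

**Step count**
Total: 9 steps. Longest linear sequence: 8 steps (steps 1, 2, 4, 5, 6, 7, 8, 9); step 3 is a one-step side branch.

**Three steps most likely to fail, with fallbacks**

Step 4. Free succinaldehyde can oligomerise or add twice under amine catalysis, and three operations share one flask. Fallback: set out from 5 and replace 7 by commercial pent-4-enal as a masked succinaldehyde. The same prolinol silyl ether catalysed Michael addition gives methyl (8R,9R)-9-formyl-8-(nitromethyl)dodec-11-enoate F1. Ozonolysis of its terminal alkene (O3, CH2Cl2, −78 °C; then Me2S) unveils the second aldehyde and arrives at 9, which is cyclised with iPr2NEt and olefinated with 8 as in step 4.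

Step 6. The chloroborane may give an insufficient 15S:15R ratio or react sluggishly next to the nitroalkene. Fallback: set out from 11 and reduce before the nitroalkene exists. Use (R)-tetrahydro-1-methyl-3,3-diphenyl-1H,3H-pyrrolo[1,2-c][1,3,2]oxazaborole (10 mol %) with catecholborane in toluene at −78 °C, where the alkenyl group again acts as the large substituent. This gives methyl 7-[(1R,5R)-3-hydroxy-5-[(1E,3S)-3-hydroxyoct-1-en-1-yl]-2-nitrocyclopentyl]heptanoate F2. Dehydration on acidic Al2O3 as in step 5 then comes back to the route at 14, bypassing 12.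

Step 7. γ-Deprotonation may be slow, oxygen may attack the wrong terminus of the dienyl nitronate, or the product enone may isomerise under base. Fallback: set out from 14 and make the saturated ketone first, then desaturate regioselectively.
- Conjugate reduction with NaBH4 in THF/MeOH at 0 °C gives methyl 7-[(1R,5R)-5-[(1E,3S)-3-hydroxyoct-1-en-1-yl]-2-nitrocyclopentyl]heptanoate F3.
- A reductive Nef reaction (NaOMe, MeOH; then aqueous TiCl3 buffered with NH4OAc) gives methyl 7-[(1R,2R)-2-[(1E,3S)-3-hydroxyoct-1-en-1-yl]-5-oxocyclopentyl]heptanoate F4 (11-deoxy-PGE1 methyl ester).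
- Kinetic enolisation at the unsubstituted C10 with in-situ silylation (LiN(iPr)2, 2.2 equiv, Me3SiCl, THF, −78 °C) gives methyl 7-[(1R,5R)-2-(trimethylsilyloxy)-5-[(1E,3S)-3-(trimethylsilyloxy)oct-1-en-1-yl]cyclopent-2-en-1-yl]heptanoate F5.
- Saegusa–Ito oxidation with Pd(OAc)2 (1 equiv) in MeCN gives methyl 7-[(1R,2S)-5-oxo-2-[(1E,3S)-3-(trimethylsilyloxy)oct-1-en-1-yl]cyclopent-3-en-1-yl]heptanoate F6.
- Brief treatment with citric acid in MeOH removes the silyl ether and comes back to the route at 15.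

**Further compounds**
F1 | step 4 | methyl (8R,9R)-9-formyl-8-(nitromethyl)dodec-11-enoate | O=C[C@H](CC=C)[C@@H](CCCCCCC(=O)OC)C[N+](=O)[O-]
F2 | step 6 | methyl 7-[(1R,5R)-3-hydroxy-5-[(1E,3S)-3-hydroxyoct-1-en-1-yl]-2-nitrocyclopentyl]heptanoate (epimer mixture at the nitro and ring hydroxy carbons) | CCCCC[C@H](O)/C=C/[C@H]1CC(O)C([N+](=O)[O-])[C@@H]1CCCCCCC(=O)OC
F3 | step 7 | methyl 7-[(1R,5R)-5-[(1E,3S)-3-hydroxyoct-1-en-1-yl]-2-nitrocyclopentyl]heptanoate (epimer mixture at the nitro carbon) | CCCCC[C@H](O)/C=C/[C@H]1CCC([N+](=O)[O-])[C@@H]1CCCCCCC(=O)OC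
F4 | step 7 | methyl 7-[(1R,2R)-2-[(1E,3S)-3-hydroxyoct-1-en-1-yl]-5-oxocyclopentyl]heptanoate | CCCCC[C@H](O)/C=C/[C@H]1CCC(=O)[C@@H]1CCCCCCC(=O)OC
F5 | step 7 | methyl 7-[(1R,5R)-2-(trimethylsilyloxy)-5-[(1E,3S)-3-(trimethylsilyloxy)oct-1-en-1-yl]cyclopent-2-en-1-yl]heptanoate | CCCCC[C@H](O[Si](C)(C)C)/C=C/[C@H]1CC=C(O[Si](C)(C)C)[C@@H]1CCCCCCC(=O)OC
F6 | step 7 | methyl 7-[(1R,2S)-5-oxo-2-[(1E,3S)-3-(trimethylsilyloxy)oct-1-en-1-yl]cyclopent-3-en-1-yl]heptanoate | CCCCC[C@H](O[Si](C)(C)C)/C=C/[C@H]1C=CC(=O)[C@@H]1CCCCCCC(=O)OC
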